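**Retrosynthetic overview**
- Ring C is the only ring built, and it is closed last. Its C2=C3 double bond comes from dehydration of a 3-hydroxyisoflavanone.
- Key disconnection C3–C4: an N-heterocyclic carbene turns the aldehyde carbon of a salicylaldehyde phenacyl ether into an acyl anion equivalent, which attacks the aryl ketone carbon.
- O1–C2: ether formation between 2-hydroxy-4-methoxy-3-prenylbenzaldehyde and 2-chloro-1-(2,4,5-trimethoxyphenyl)ethanone.
- Ring A piece: C3-prenylation, then 4-O-methylation, of 2,4-dihydroxybenzaldehyde.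
- Ring B piece: Friedel–Crafts chloroacetylation of 1,2,4-trimethoxybenzene.

Assumption: the SMILES has no stereocentre and no stereogenic double bond, so prebarbigerone is achiral and there is no enantiomer to choose. The one carbon stereocentre that appears on the way (C3 of 10 and 11) is racemic and is erased in the same flask.

**Step 1**
Reactants: 1 2,4-dihydroxybenzaldehyde; 2 prenyl bromide (1-bromo-3-methylbut-2-ene)
Product: 3 2,4-dihydroxy-3-(3-methylbut-2-en-1-yl)benzaldehyde
Conditions: KOH (1.1 equiv), H2O, 0 °C to rt, 16 h; acidify; chromatography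
Reagents that add atoms: none
Why: Phenolate C-alkylation (direct C-prenylation): in water the phenolate oxygens are hydrogen-bonded, so the soft allylic bromide is attacked by carbon, mainly at C3 (ortho to both oxygens), and the 5-prenyl and O-prenyl isomers are separated (expect 30–40 %); no stereocentre forms.

**Step 2**
Reactants: 3 2,4-dihydroxy-3-(3-methylbut-2-en-1-yl)benzaldehyde
Product: 4 2-hydroxy-4-methoxy-3-(3-methylbut-2-en-1-yl)benzaldehyde
Conditions: MeI (1.05 equiv), K2CO3 (1.0 equiv), acetone, rt to 40 °C
Reagents that add atoms: iodomethane (MeI), CI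
Why: Williamson ether synthesis, site-selective because the 2-OH is hydrogen-bonded to the aldehyde and is much less acidic and nucleophilic than the free 4-OH, so one equivalent of base and MeI methylates O4 only.

**Step 3**
Reactants: 5 1,2,4-trimethoxybenzene; 6 chloroacetyl chloride
Product: 7 2-chloro-1-(2,4,5-trimethoxyphenyl)ethan-1-one
Conditions: AlCl3 (1.1 equiv), CH2Cl2, −10 to 0 °C, 1 h; ice/aq. HCl quench
Reagents that add atoms: none
Why: Friedel–Crafts acylation at C5 of 5, the only open position para to one methoxy group and ortho to another, run cold and short with barely more than one equivalent of AlCl3 so that the methoxy group ortho to the new ketone is not cleaved.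

**Step 4**
Reactants: 4 2-hydroxy-4-methoxy-3-(3-methylbut-2-en-1-yl)benzaldehyde; 7 2-chloro-1-(2,4,5-trimethoxyphenyl)ethan-1-one
Product: 8 4-methoxy-3-(3-methylbut-2-en-1-yl)-2-[2-oxo-2-(2,4,5-trimethoxyphenyl)ethoxy]benzaldehyde
Conditions: K2CO3 (1.5 equiv), DMF, rt, 12 h
Reagents that add atoms: none
Why: Williamson ether synthesis (SN2 at a very reactive alpha-chloro ketone), kept at room temperature with a weak base so that 8 does not go on by intramolecular aldol condensation to the 2-aroylbenzofuran (Rap–Stoermer reaction).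

**Step 5**
Reactants: 8 4-methoxy-3-(3-methylbut-2-en-1-yl)-2-[2-oxo-2-(2,4,5-trimethoxyphenyl)ethoxy]benzaldehyde
Product: 12 prebarbigerone (7-methoxy-8-(3-methylbut-2-en-1-yl)-3-(2,4,5-trimethoxyphenyl)-4H-chromen-4-one), via Breslow enaminol 9 (not isolated), via 3-hydroxyisoflavanone 10 (not isolated), via chlorosulfite 11 (not isolated)
Conditions: 2-(pentafluorophenyl)-6,7-dihydro-5H-pyrrolo[2,1-c][1,2,4]triazol-2-ium tetrafluoroborate (10 mol %), Et3N (20 mol %), CH2Cl2, N2, rt to 35 °C, 12–24 h; then same flask, pyridine (5 equiv), SOCl2 (1.5 equiv), 0 °C to rt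
Reagents that add atoms: none
Why: Carbene-catalysed intramolecular crossed benzoin reaction followed by alcohol dehydration: the carbene adds to the aldehyde and a proton shift gives enaminol 9, an acyl anion equivalent whose former carbonyl carbon attacks the ketone carbon in a 6-exo closure (two naturally electrophilic carbons become C4–C3) to give racemic carbinol 10, and its stereocentre is erased when chlorosulfite 11 ionises at the trimethoxyphenyl-stabilised carbon and loses a C2 proton to form the conjugated 4-pyranone.

**Compound list**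
1 | 2,4-dihydroxybenzaldehyde | O=Cc1ccc(O)cc1O | starting material
2 | prenyl bromide (1-bromo-3-methylbut-2-ene) | CC(C)=CCBr | starting material
3 | 2,4-dihydroxy-3-(3-methylbut-2-en-1-yl)benzaldehyde | O=Cc1ccc(O)c(CC=C(C)C)c1O | intermediate
4 | 2-hydroxy-4-methoxy-3-(3-methylbut-2-en-1-yl)benzaldehyde | O=Cc1ccc(OC)c(CC=C(C)C)c1O | intermediate
5 | 1,2,4-trimethoxybenzene | COc1ccc(OC)c(OC)c1 | starting material
6 | chloroacetyl chloride | O=C(Cl)CCl | starting material
7 | 2-chloro-1-(2,4,5-trimethoxyphenyl)ethan-1-one | COc1cc(OC)c(C(=O)CCl)cc1OC | intermediate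
8 | 4-methoxy-3-(3-methylbut-2-en-1-yl)-2-[2-oxo-2-(2,4,5-trimethoxyphenyl)ethoxy]benzaldehyde | COc1cc(OC)c(C(=O)COc2c(C=O)ccc(OC)c2CC=C(C)C)cc1OC | intermediate
9 | Breslow enaminol of 8 with the pentafluorophenyl pyrrolotriazolylidene (enol alkene geometry not fixed) | COc1cc(OC)c(C(=O)COc2c(C(O)=C3N(c4c(F)c(F)c(F)c(F)c4F)N=C4CCCN34)ccc(OC)c2CC=C(C)C)cc1OC | intermediate
10 | racemic 3-hydroxy-7-methoxy-8-(3-methylbut-2-en-1-yl)-3-(2,4,5-trimethoxyphenyl)chroman-4-one | COc1cc(OC)c(C2(O)COc3c(CC=C(C)C)c(OC)ccc3C2=O)cc1OC | intermediate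
11 | racemic O-chlorosulfite of 10 | COc1cc(OC)c(C2(OS(=O)Cl)COc3c(CC=C(C)C)c(OC)ccc3C2=O)cc1OC | intermediate
12 | prebarbigerone (achiral) | COc1cc(OC)c(-c2coc3c(CC=C(C)C)c(OC)ccc3c2=O)cc1OC | target

**Total step count:** 5. **Longest linear sequence:** 4 (steps 1, 2, 4, 5).

**Steps most likely to fail**

Step 5. The 2,4,5-trimethoxybenzoyl ketone is electron-rich and ortho-substituted, so it may be too poor an acceptor for 9. The amine base can also divert 8 to the 2-aroylbenzofuran. The fallback sets out from 8 and comes back at 10. It replaces the redox-neutral carbene catalysis with a reductive ketyl–carbonyl (pinacol) cyclisation. SmI2 (2.2 equiv) in THF/t-BuOH at −78 °C reduces the aromatic aldehyde first. Its ketyl closes onto the samarium-bound ketone faster than the aryloxy group is expelled. This gives 7-methoxy-8-(3-methylbut-2-en-1-yl)-3-(2,4,5-trimethoxyphenyl)chromane-3,4-diol F1 (racemic; the cis/trans ratio does not matter). IBX in DMSO at rt then oxidises only the secondary benzylic alcohol, without glycol cleavage, to 10. Compound 10 is isolated and dehydrated with SOCl2/pyridine as in the second stage of step 5.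

Step 1. C- versus O-alkylation and C3 versus C5 selectivity are only moderate, so the yield is low. The fallback sets out from 1 and comes back at 3. It delivers the prenyl group by a sigmatropic shift instead of direct alkylation.
- The free 4-OH of 1 is etherified with 3-chloro-3-methylbut-1-yne (K2CO3, acetone, reflux) to give 2-hydroxy-4-[(2-methylbut-3-yn-2-yl)oxy]benzaldehyde F2.
- Semihydrogenation (H2, Pd/CaCO3 poisoned with Pb(OAc)2, quinoline, EtOAc) gives 2-hydroxy-4-[(2-methylbut-3-en-2-yl)oxy]benzaldehyde F3.
- An aromatic Claisen rearrangement (N,N-diethylaniline, about 130 °C) moves the inverted allyl unit to C3, the position favoured by bond fixation in the chelated ring, to give 3.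

Step 4. The hindered, chelated phenol may alkylate slowly, and carbonate base can push 8 into the Rap–Stoermer condensation. The fallback sets out from 7 and comes back at 8. It forms the ether by redox dehydration without carbonate base.
- HCO2Na in aqueous ethanol at reflux displaces chloride from 7 to give 2-oxo-2-(2,4,5-trimethoxyphenyl)ethyl formate F4.
- F4 is hydrolysed in the same pot to 2-hydroxy-1-(2,4,5-trimethoxyphenyl)ethan-1-one F5.
- Mitsunobu coupling of F5 with phenol 4 (PPh3, DIAD, THF, 0 °C to rt) gives 8.

**Further compounds**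
F1 | step 5 | 7-methoxy-8-(3-methylbut-2-en-1-yl)-3-(2,4,5-trimethoxyphenyl)chromane-3,4-diol (racemic, diastereomer mixture) | COc1cc(OC)c(C2(O)COc3c(CC=C(C)C)c(OC)ccc3C2O)cc1OC
F2 | step 1 | 2-hydroxy-4-[(2-methylbut-3-yn-2-yl)oxy]benzaldehyde | O=Cc1ccc(OC(C)(C)C#C)cc1O
F3 | step 1 | 2-hydroxy-4-[(2-methylbut-3-en-2-yl)oxy]benzaldehyde | O=Cc1ccc(OC(C)(C)C=C)cc1O
F4 | step 4 | 2-oxo-2-(2,4,5-trimethoxyphenyl)ethyl formate | COc1cc(OC)c(C(=O)COC=O)cc1OC
F5 | step 4 | 2-hydroxy-1-(2,4,5-trimethoxyphenyl)ethan-1-one | COc1cc(OC)c(C(=O)CO)cc1OC
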